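The number I began with was 10, the equilibrium constant of the pairing step times the charged [X], and being above one it warned me that the catalyst charged was not the catalyst working.

| flask | J | Z | X | L | time | remark |
|---|---|---|---|---|---|---|
| elm | 0.10 M | 0.400 M (fed, over 2.0 h) | 0.10 mM | 0.36 mM | 2.5 h | all else is in the flask from the start; the feed brings no volume worth counting |
| ash | 0.10 M | 0.400 M | 0.10 mM | 0.36 mM | 2.5 h | everything together at the start |
| cedar | 0.10 M (fed, over 2.0 h) | 0.400 M | 0.10 mM | 0.36 mM | 2.5 h | all else is in the flask from the start; the feed brings no volume worth counting |

    J + Z + X → X + Q (k1 = 37 /M²/s)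
    X + X ⇌ X2 (K2 = 1.0 × 10⁵ /M, k2 = 26 /M/s)
    X + L ⇌ X.L (K3 = 1300 /M, k3 = 8.3 /M/s)

- two of one species on the left: rate k times its square, two consumed each time
- run time (elm): 2.5 h

- the flask that comes out highest in amount of Q, in percent of the J charged, or "all alike" when all lie within 1.5 percentage points (elm / ash / cedar / all alike)
- Q at the end, in percent of the J charged, elm
- Q at the end, in percent of the J charged, ash
- Q at the end, in percent of the J charged, cedar

I took both catalyst equilibria as standing from the start and [L] as charged, and solved for free X, counting two X in each X2.

| form | share of the catalyst charged |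
|---|---|
| X | 19.0 % |
| X2 | 72.1 % |
| X.L | 8.89 % |

I read the table from the bottom. X.L held 8.89 %, less than the 72.1 % in X2, so the pairing was the main loss. The top row was what worked: 0.0190 mM of free X. That gave the working constant, the first step's constant times free [X], 7.03 × 10⁻⁴ /M/s, and the count of lifetimes of J is this constant times [Z] times time.

At the charged [Z], one lifetime of J was 0.988 h, so the 2.5 h of ash counted 2.53 lifetimes if [Z] had stayed at its charge. The exact second-order sum, with Z falling, gave 88.3 % Q in ash.

In cedar, Z stood in excess of the fed J, so J decayed pseudo-first-order. With [Z] held at 0.350 M, the feed and the decay gave 69.9 % Q.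

Elm had no closed form, but ignoring the Z consumed gave a ceiling of 78.1 %, below ash, so I committed to ash.

The forecast named ash, with 73.5 % for elm, 91 % for ash, above my ash, and 70 % for cedar, holding that “feeding either one over 2 h costs reaction time”.

The flasks gave 90.7 % in ash, 73.5 % in elm and 70.5 % in cedar, so ash stood highest. Free X in ash read 19.0 % of the catalyst charged at 2.50 h. In elm, the mean [Z] of 0.175 M over the feed gave 0.887 lifetimes with 7.03 × 10⁻⁴ /M/s, so 41.2 % of J left, and the reading at 2.00 h was 40.4 %. Ash with 0.10 M of Z has equal J and Z, so the same constant gives 38.7 % Q; that flask gave 41.4 %.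

(The rate constants belong to no real substance; what happens was integrated by code.)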